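The terpenoid core is disconnected in ring A (C1, C2, C3, C4, C5, C10), which is closed last by an Ireland–Claisen rearrangement of a lactone enolate. The step exploits the γ,δ-unsaturated acid pattern C11(=O)–C10–C1–C2=C3 hidden in ring A: C11, the later ArOCH2 carbon on quaternary C10, is the carbonyl of a temporary δ-lactone whose oxygen sits on C3, trans-fused to the preformed ring B (C4–C9) and carrying an (E)-propenyl group (C2=C1–CH3) on C3. One boat [3,3] shift forms C10–C1, opens the lactone, and sets the quaternary C10 and the axial C1 methyl.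

Key step: step 6

Remark on numbering: C1 = CH(CH3) next to C10; C2, C3 = CH2; C4 = angular C(CH3); C5 = ring-fusion CH; C6, C7 = CH2; C8 = C=O; C9 = CH(CH3); C10 = C(CH3)(C11H2OAr). Ring A = C1-C2-C3-C4-C5-C10, ring B = C4-C5-C6-C7-C8-C9.
Remark: C10 (the propanoate α-carbon) is carried as an epimeric mixture in 3 and 6 to 10; it becomes trigonal in step 6, so the mixture is of no consequence.
Assumption: the chiral catalyst of step 3 induces in the sense of its usual model (alkynyl group in the π-binding position); if this sense proves opposite, the antipodal catalyst is used. In step 1 the catalyst enantiomer is chosen to deliver Re-face attack at the enone β-carbon.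

Step 1
Reactants: 1 2-methylcyclohex-2-en-1-one; 2 1-methoxy-1-(trimethylsilyloxy)prop-1-ene
Product: 3 methyl 2-[(1S)-2-methyl-3-(trimethylsilyloxy)cyclohex-2-en-1-yl]propanoate
Conditions: chiral oxazaborolidinium triflimide [from α,α-diphenylprolinol, o-tolylboronic acid and HNTf2] (10 mol %, its enantiomer chosen for (1S)-3), Ph3PO (20 mol %), toluene, −20 °C
Reagents that add atoms: none
Why: Catalytic asymmetric Mukaiyama–Michael addition, in which the catalyst-bound enone should be attacked at its β-carbon (C5) on the Re face to set C5, while silyl transfer to the enolate oxygen fixes the tetrasubstituted C4=C9 enol ether needed for step 2.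

Step 2
Reactants: 3 methyl 2-[(1S)-2-methyl-3-(trimethylsilyloxy)cyclohex-2-en-1-yl]propanoate; 4 but-2-ynoic acid
Product: 6 methyl 2-[(1S,2S)-2-(but-2-ynoyl)-2-methyl-3-oxocyclohexyl]propanoate, via but-2-ynoyl chloride 5 (not isolated)
Conditions: 4, (COCl)2, cat. DMF, CH2Cl2, 0 to 25 °C, evaporation; then 3, ZnCl2 (10 mol %), CH2Cl2/Et2O, −20 to 25 °C
Reagents that add atoms: none
Why: Lewis-acid-mediated C-acylation of the silyl enol ether should create the quaternary C4 centre anti to the pseudoaxial C5 side chain (A-1,2 strain), which places the acyl carbon C3 trans to C10 as the later trans ring fusion requires.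

Step 3
Reactants: 6 methyl 2-[(1S,2S)-2-(but-2-ynoyl)-2-methyl-3-oxocyclohexyl]propanoate
Product: 8 (1S,4aS,8aR)-4,8a-dimethyl-1-(prop-1-yn-1-yl)-4a,5,6,7-tetrahydro-1H-isochromene-3,8(4H,8aH)-dione, via hydroxy ester 7 (not isolated)
Conditions: Ru[(R,R)-TsNCHPhCHPhNH](p-cymene) (2 mol %), iPrOH, 25 °C; then CSA (10 mol %), toluene, 60 °C
Reagents that add atoms: none
Why: Asymmetric transfer hydrogenation should reduce the ynone much faster than the dialkyl ketone and set C3 (S) under catalyst control, after which acid-catalysed transesterification closes the trans-fused δ-lactone with the alkynyl group cis to the C4 methyl.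

Step 4
Reactants: 8 (1S,4aS,8aR)-4,8a-dimethyl-1-(prop-1-yn-1-yl)-4a,5,6,7-tetrahydro-1H-isochromene-3,8(4H,8aH)-dione
Product: 9 (1S,4aS,8aR)-4,8a-dimethyl-1-[(E)-prop-1-en-1-yl]-4a,5,6,7-tetrahydro-1H-isochromene-3,8(4H,8aH)-dione
Conditions: H2 (10 bar), [Cp*Ru(MeCN)3]PF6 (5 mol %), CH2Cl2, 25 °C
Reagents that add atoms: none
Why: Ruthenium-catalysed trans-hydrogenation of the internal alkyne (anti delivery of H2) should give the (E)-propenyl group without touching ketone or lactone, and no stereocentre is formed.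

Step 5
Reactants: 9 (1S,4aS,8aR)-4,8a-dimethyl-1-[(E)-prop-1-en-1-yl]-4a,5,6,7-tetrahydro-1H-isochromene-3,8(4H,8aH)-dione
Product: 10 (1S,4aS,8aR)-4,8a-dimethyl-3-oxo-1-[(E)-prop-1-en-1-yl]-3,4,4a,5,6,8a-hexahydro-1H-isochromen-8-yl trifluoromethanesulfonate
Conditions: KN(SiMe3)2, PhNTf2, THF, −78 °C
Reagents that add atoms: N-phenylbis(trifluoromethanesulfonimide), O=S(=O)(N(c1ccccc1)S(=O)(=O)C(F)(F)F)C(F)(F)F
Why: Enol triflate formation by kinetic deprotonation of the only unhindered α-CH2 (C8; C4 is quaternary and the lactone α-H is tertiary) masks the ketone as the handle for the C9 methyl group and leaves C10–H as the sole enolisable position.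

Step 6
Reactants: 10 (1S,4aS,8aR)-4,8a-dimethyl-3-oxo-1-[(E)-prop-1-en-1-yl]-3,4,4a,5,6,8a-hexahydro-1H-isochromen-8-yl trifluoromethanesulfonate
Product: 13 (1R,2R,4aS,8aR)-1,2,4a-trimethyl-5-[(trifluoromethanesulfonyl)oxy]-1,2,4a,7,8,8a-hexahydronaphthalene-1-carboxylic acid, via silyl ketene acetal 11 (not isolated), via trimethylsilyl ester 12 (not isolated)
Conditions: LiN(iPr)2, Me3SiCl/Et3N, THF, −78 to 25 °C; then toluene, 110 °C; then 1 M HCl, THF, 25 °C
Reagents that add atoms: none
Why: LiN(iPr)2 removes the only acidic proton (C10–H), Me3SiCl traps the lactone enolate on oxygen, and the cyclic silyl ketene acetal undergoes a [3,3]-sigmatropic Ireland–Claisen shift in which C10–C1 forms while the lactone C3–O bond breaks. The closest known reaction type is the lactone-enolate Claisen rearrangement of 6-alkenyl δ-valerolactones to cyclohex-3-ene-1-carboxylic acids. Ring A is closed by suprafacial C10–C1 bond formation across the lactone through a boat transition state, the chair being impossible because the C4–C5 bond ties both termini together; the long partial bonds should let the boat twist enough to accommodate the trans fusion to ring B. C10 is controlled by the C3 stereocentre (the allyl unit reaches the ketene acetal face on which the propenyl group sits, cis to the C4 methyl, so the C10 methyl ends up β and C11 α), and C1 by the (E)-alkene geometry in the boat (C1 methyl on the side of C11, axial in the final chair). The step needs O- rather than C-silylation and a single enolisation site, secured by the tertiary C10 centre and by the ketone being masked as its enol triflate; C4 and C5 are untouched.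

Step 7
Reactants: 13 (1R,2R,4aS,8aR)-1,2,4a-trimethyl-5-[(trifluoromethanesulfonyl)oxy]-1,2,4a,7,8,8a-hexahydronaphthalene-1-carboxylic acid
Product: 14 (1R,2R,4aS,8aR)-1,2,4a,5-tetramethyl-1,2,4a,7,8,8a-hexahydronaphthalene-1-carboxylic acid
Conditions: MeZnCl (3 equiv), Pd(PPh3)4 (5 mol %), THF, 50 °C
Reagents that add atoms: methylzinc chloride, C[Zn]Cl
Why: Negishi cross-coupling of the cyclohexenyl triflate installs the C9 methyl group; it is placed after step 6 because the allylic lactone of 9 and 10 would ionise with zerovalent palladium.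

Step 8
Reactants: 14 (1R,2R,4aS,8aR)-1,2,4a,5-tetramethyl-1,2,4a,7,8,8a-hexahydronaphthalene-1-carboxylic acid
Product: 15 (1R,2R,4aS,8aR)-1,2,4a,5-tetramethyl-1,2,3,4,4a,7,8,8a-octahydronaphthalene-1-carboxylic acid
Conditions: H2 (4 bar), RhCl(PPh3)3 (5 mol %), toluene/EtOH, 40 °C
Reagents that add atoms: none
Why: Homogeneous hydrogenation with RhCl(PPh3)3 should reduce the cis-disubstituted C2=C3 alkene of ring A and leave the hindered trisubstituted C8=C9 alkene, and no stereocentre is formed.

Step 9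
Reactants: 15 (1R,2R,4aS,8aR)-1,2,4a,5-tetramethyl-1,2,3,4,4a,7,8,8a-octahydronaphthalene-1-carboxylic acid
Product: 16 (1R,2R,4aR,5R,6R,8aS)-5-(hydroxymethyl)-1,5,6,8a-tetramethyldecahydronaphthalen-2-ol
Conditions: BH3·THF (4 equiv), THF, 0 to 25 °C; then NaOH, H2O2, H2O, 0 to 40 °C
Reagents that add atoms: hydrogen peroxide, OO
Why: Hydroboration–oxidation should add syn and anti-Markovnikov to C8=C9 from the α-face opposite the axial C4 methyl (C9–H α, C9 methyl β, C8–OH α), while borane also reduces the carboxylic acid to the C11 primary alcohol.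

Step 10
Reactants: 16 (1R,2R,4aR,5R,6R,8aS)-5-(hydroxymethyl)-1,5,6,8a-tetramethyldecahydronaphthalen-2-ol
Product: 17 (1R,4aR,5R,6R,8aS)-5-(hydroxymethyl)-1,5,6,8a-tetramethyloctahydronaphthalen-2(1H)-one
Conditions: NaOCl (aq), AcOH, 20 °C
Reagents that add atoms: none
Why: Hypochlorite in acetic acid oxidises secondary alcohols much faster than primary ones, so the C8 ketone should form selectively with the C9 methyl in its more stable equatorial position.

Step 11
Reactants: 17 (1R,4aR,5R,6R,8aS)-5-(hydroxymethyl)-1,5,6,8a-tetramethyloctahydronaphthalen-2(1H)-one; 18 7-hydroxy-2H-chromen-2-one (umbelliferone)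
Product: 19 7-{[(1R,2R,4aS,5R,8aR)-1,2,4a,5-tetramethyl-6-oxodecahydronaphthalen-1-yl]methoxy}-2H-chromen-2-one
Conditions: PPh3, DIAD, toluene, 0 to 80 °C
Reagents that add atoms: none
Why: Mitsunobu etherification of the primary (neopentyl) alcohol with the acidic phenol forms the C11–O–aryl bond without a base that could open the coumarin lactone, and no stereocentre is touched.

Compound list
1 | 2-methylcyclohex-2-en-1-one | CC1=CCCCC1=O | starting material
2 | 1-methoxy-1-(trimethylsilyloxy)prop-1-ene (E/Z mixture) | CC=C(OC)O[Si](C)(C)C | starting material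
3 | methyl 2-[(1S)-2-methyl-3-(trimethylsilyloxy)cyclohex-2-en-1-yl]propanoate (α-carbon epimers) | COC(=O)C(C)[C@@H]1CCCC(O[Si](C)(C)C)=C1C | intermediate
4 | but-2-ynoic acid | CC#CC(=O)O | starting material
5 | but-2-ynoyl chloride | CC#CC(=O)Cl | intermediate
6 | methyl 2-[(1S,2S)-2-(but-2-ynoyl)-2-methyl-3-oxocyclohexyl]propanoate | COC(=O)C(C)[C@@H]1CCCC(=O)[C@@]1(C)C(=O)C#CC | intermediate
7 | methyl 2-[(1S,2R)-2-[(1S)-1-hydroxybut-2-yn-1-yl]-2-methyl-3-oxocyclohexyl]propanoate | COC(=O)C(C)[C@@H]1CCCC(=O)[C@@]1(C)[C@@H](O)C#CC | intermediate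
8 | (1S,4aS,8aR)-4,8a-dimethyl-1-(prop-1-yn-1-yl)-4a,5,6,7-tetrahydro-1H-isochromene-3,8(4H,8aH)-dione (trans-fused keto δ-lactone) | CC#C[C@@H]1OC(=O)C(C)[C@@H]2CCCC(=O)[C@@]12C | intermediate
9 | (1S,4aS,8aR)-4,8a-dimethyl-1-[(E)-prop-1-en-1-yl]-4a,5,6,7-tetrahydro-1H-isochromene-3,8(4H,8aH)-dione | C/C=C/[C@@H]1OC(=O)C(C)[C@@H]2CCCC(=O)[C@@]12C | intermediate
10 | (1S,4aS,8aR)-4,8a-dimethyl-3-oxo-1-[(E)-prop-1-en-1-yl]-3,4,4a,5,6,8a-hexahydro-1H-isochromen-8-yl trifluoromethanesulfonate | C/C=C/[C@@H]1OC(=O)C(C)[C@@H]2CCC=C(OS(=O)(=O)C(F)(F)F)[C@@]12C | intermediate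
11 | O-trimethylsilyl ketene acetal of 10 (C10=C11 double bond, OSiMe3 on C11; C3, C4, C5 as in 10) | C/C=C/[C@@H]1OC(O[Si](C)(C)C)=C(C)[C@@H]2CCC=C(OS(=O)(=O)C(F)(F)F)[C@@]12C | intermediate
12 | trimethylsilyl (1R,2R,4aS,8aR)-1,2,4a-trimethyl-5-[(trifluoromethanesulfonyl)oxy]-1,2,4a,7,8,8a-hexahydronaphthalene-1-carboxylate | C[C@@H]1C=C[C@@]2(C)[C@@H](CCC=C2OS(=O)(=O)C(F)(F)F)[C@]1(C)C(=O)O[Si](C)(C)C | intermediate
13 | (1R,2R,4aS,8aR)-1,2,4a-trimethyl-5-[(trifluoromethanesulfonyl)oxy]-1,2,4a,7,8,8a-hexahydronaphthalene-1-carboxylic acid | C[C@@H]1C=C[C@@]2(C)[C@@H](CCC=C2OS(=O)(=O)C(F)(F)F)[C@]1(C)C(=O)O | intermediate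
14 | (1R,2R,4aS,8aR)-1,2,4a,5-tetramethyl-1,2,4a,7,8,8a-hexahydronaphthalene-1-carboxylic acid | C[C@@H]1C=C[C@@]2(C)[C@@H](CCC=C2C)[C@]1(C)C(=O)O | intermediate
15 | (1R,2R,4aS,8aR)-1,2,4a,5-tetramethyl-1,2,3,4,4a,7,8,8a-octahydronaphthalene-1-carboxylic acid | C[C@@H]1CC[C@@]2(C)[C@@H](CCC=C2C)[C@]1(C)C(=O)O | intermediate
16 | (1R,2R,4aR,5R,6R,8aS)-5-(hydroxymethyl)-1,5,6,8a-tetramethyldecahydronaphthalen-2-ol | C[C@@H]1CC[C@@]2(C)[C@@H](CC[C@@H](O)[C@@H]2C)[C@]1(C)CO | intermediate
17 | (1R,4aR,5R,6R,8aS)-5-(hydroxymethyl)-1,5,6,8a-tetramethyloctahydronaphthalen-2(1H)-one | C[C@@H]1CC[C@@]2(C)[C@@H](CCC(=O)[C@@H]2C)[C@]1(C)CO | intermediate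
18 | 7-hydroxy-2H-chromen-2-one (umbelliferone) | O=c1ccc2ccc(O)cc2o1 | starting material
19 | 7-{[(1R,2R,4aS,5R,8aR)-1,2,4a,5-tetramethyl-6-oxodecahydronaphthalen-1-yl]methoxy}-2H-chromen-2-one | C[C@@H]1CC[C@@]2(C)[C@@H](CCC(=O)[C@@H]2C)[C@]1(C)COc1ccc2ccc(=O)oc2c1 | target

Total step count: 11. Longest linear sequence: 11 steps (1 to 19).

Steps most likely to fail

Step 6. The tertiary C10–H of the hindered lactone may be removed too slowly, or the silyl ketene acetal may be lost (C-silylation, hydrolysis, thermal decay) before the twisted boat transition state, strained by the trans ring fusion, is reached. The fallback needs no enolate and tolerates much higher temperature. It sets out from 10: reduction with iBu2AlH at −78 °C should give the lactol F1, and dehydration (MsCl, Et3N) the cyclic allyl vinyl ether F2. Thermal Claisen rearrangement of F2 (sealed tube, 180 to 200 °C) should give the ring A aldehyde F3 with the same stereochemical course, and chlorite oxidation (NaClO2, NaH2PO4, 2-methylbut-2-ene) brings the route back at 13.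

Step 1. The α-methyl group of 1 may slow and perturb binding to the chiral Lewis acid, so that facial discrimination is poor or a racemic silyl-cation-catalysed pathway competes. The fallback introduces the methyl group after the asymmetric C–C bond formation. It sets out from 2: the same catalysis with unsubstituted cyclohex-2-en-1-one and the appropriate catalyst enantiomer should give the silyl enol ether F4; MeLi then MeI methylates the regiodefined lithium enolate trans to the side chain to give the ketone F5; thermodynamic silylation (Me3SiCl, NaI, Et3N, MeCN) comes back at 3.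

Step 4. Over-reduction to the propyl group, migration of the double bond, or incomplete E selectivity may occur on the propargylic ester. The fallback replaces direct hydrogenation by a two-stage addition. It sets out from 8: ruthenium-catalysed trans-hydrosilylation with (EtO)3SiH should give the (Z)-vinylsilane F6, and protodesilylation (CuI, Bu4NF) comes back at 9 with the methyl group trans to C3.

Further compounds
F1 | step 6 | (1S,4aS,8aR)-3-hydroxy-4,8a-dimethyl-1-[(E)-prop-1-en-1-yl]-3,4,4a,5,6,8a-hexahydro-1H-isochromen-8-yl trifluoromethanesulfonate (lactol) | C/C=C/[C@@H]1OC(O)C(C)[C@@H]2CCC=C(OS(=O)(=O)C(F)(F)F)[C@@]12C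
F2 | step 6 | (1S,4aS,8aR)-4,8a-dimethyl-1-[(E)-prop-1-en-1-yl]-4a,5,6,8a-tetrahydro-1H-isochromen-8-yl trifluoromethanesulfonate (cyclic enol ether) | C/C=C/[C@@H]1OC=C(C)[C@@H]2CCC=C(OS(=O)(=O)C(F)(F)F)[C@@]12C
F3 | step 6 | (1R,2R,4aS,8aR)-1,2,4a-trimethyl-5-[(trifluoromethanesulfonyl)oxy]-1,2,4a,7,8,8a-hexahydronaphthalene-1-carbaldehyde | C[C@@H]1C=C[C@@]2(C)[C@@H](CCC=C2OS(=O)(=O)C(F)(F)F)[C@]1(C)C=O
F4 | step 1 | methyl 2-[(1R)-3-(trimethylsilyloxy)cyclohex-2-en-1-yl]propanoate | COC(=O)C(C)[C@@H]1CCCC(O[Si](C)(C)C)=C1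
F5 | step 1 | methyl 2-[(1R,2S)-2-methyl-3-oxocyclohexyl]propanoate | COC(=O)C(C)[C@@H]1CCCC(=O)[C@H]1C
F6 | step 4 | (1S,4aS,8aR)-4,8a-dimethyl-1-[(Z)-2-(triethoxysilyl)prop-1-en-1-yl]-4a,5,6,7-tetrahydro-1H-isochromene-3,8(4H,8aH)-dione | C/C([Si](OCC)(OCC)OCC)=C/[C@@H]1OC(=O)C(C)[C@@H]2CCCC(=O)[C@@]12C
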